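**Retrosynthetic overview**

1. The quinone ring is joined to the rest of the molecule only through the bond from its C2 to furan C2 and carries no other substituent. All six of its carbons can therefore be built on an ethynyl group at furan C2 by a Dötz benzannulation (two alkyne carbons, three carbene carbons, one CO). This gives the 4-methoxyphenol 18, which is oxidised to quinone 19 in the last step.
2. The unsubstituted methoxy(vinyl)carbene chromium complex polymerises readily and annulates poorly, so the carbene partner 15 carries a trans-SiMe3 group on the vinyl terminus. After ring closure the silicon moves from that carbon to the phenol oxygen and is removed on work-up, so the same three C–C bonds form and the same phenol results.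
3. Alkyne 10 comes from 5-bromofuran-3-carbaldehyde 1: Brown allylation sets the single (S) stereocentre, cross-metathesis gives the prenyl end, Steglich esterification adds the senecioate, and Sonogashira coupling plus desilylation place the ethynyl group on the brominated furan carbon.
4. Ring order: the furan is bought, the six-membered carbocycle is formed in step 7, and no other ring is made.

Key step: step 7

Remark: 5-bromofuran-3-carbaldehyde, (E)-(2-bromovinyl)trimethylsilane and (−)-Ipc2BOMe are taken as catalogue compounds, and the aryl O–SiMe3 bond formed in step 7 is taken to hydrolyse on mild acidic work-up.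

**Route**

Step 1
Reactants: 1 5-bromofuran-3-carbaldehyde
Product: 3 (S)-1-(5-bromofuran-3-yl)but-3-en-1-ol, via borinate ester 2 (not isolated)
Conditions: (−)-Ipc2BOMe, allylMgBr, Et2O, 0 °C to rt; then 1, −78 °C; then NaOH, H2O2, H2O, 0 °C to rt
Reagents that add atoms: allylmagnesium bromide, C=CC[Mg]Br (allyl group, passed on through (−)-B-allyldiisopinocampheylborane, C=CCB([C@@H]1C[C@@H]2C[C@@H](C2(C)C)[C@H]1C)[C@@H]1C[C@@H]2C[C@@H](C2(C)C)[C@H]1C, made in the flask from (−)-B-methoxydiisopinocampheylborane, COB([C@@H]1C[C@@H]2C[C@@H](C2(C)C)[C@H]1C)[C@@H]1C[C@@H]2C[C@@H](C2(C)C)[C@H]1C)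
Why: Brown asymmetric allylboration, in which the allyl group is delivered through a chair six-membered transition state and the isopinocampheyl groups derived from (+)-α-pinene direct it to the Si face of the aldehyde, which for an aryl-type aldehyde gives the (S)-carbinol, while the basic peroxide work-up only cleaves the B–O and B–C bonds of borinate 2.

Step 2
Reactants: 3 (S)-1-(5-bromofuran-3-yl)but-3-en-1-ol; 4 2-methylbut-2-ene
Product: 5 (S)-1-(5-bromofuran-3-yl)-4-methylpent-3-en-1-ol
Conditions: second-generation Grubbs catalyst RuCl2(=CHPh)(H2IMes)(PCy3) (5 mol %), 2-methylbut-2-ene (large excess), CH2Cl2, rt to 35 °C, sealed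
Reagents that add atoms: none
Why: Olefin cross-metathesis of the terminal alkene with a large excess of the trisubstituted olefin should cap the chain as the prenyl group with loss of propene, the homoallylic hydroxyl, the bromofuran and the stereocentre taking no part.

Step 3
Reactants: 5 (S)-1-(5-bromofuran-3-yl)-4-methylpent-3-en-1-ol; 6 3-methylbut-2-enoic acid
Product: 7 (S)-1-(5-bromofuran-3-yl)-4-methylpent-3-en-1-yl 3-methylbut-2-enoate
Conditions: DCC, DMAP (cat.), CH2Cl2, 0 °C to rt
Reagents that add atoms: none
Why: Steglich esterification acylates the secondary alcohol at oxygen, so the C–O bond of the stereocentre is not broken and the configuration is kept, and it avoids the acid chloride/amine pair that can deconjugate the acyl group through a vinylketene.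

Step 4
Reactants: 7 (S)-1-(5-bromofuran-3-yl)-4-methylpent-3-en-1-yl 3-methylbut-2-enoate; 8 ethynyltrimethylsilane
Product: 9 (S)-4-methyl-1-{5-[(trimethylsilyl)ethynyl]furan-3-yl}pent-3-en-1-yl 3-methylbut-2-enoate
Conditions: PdCl2(PPh3)2 (cat.), CuI (cat.), Et3N, THF, 45 °C
Reagents that add atoms: none
Why: Sonogashira coupling, in which zerovalent palladium inserts into the reactive C2–Br bond of the furan, the copper acetylide transmetalates and reductive elimination forms the C(sp2)–C(sp) bond, under conditions too mild to ionise the furylic ester.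

Step 5
Reactants: 9 (S)-4-methyl-1-{5-[(trimethylsilyl)ethynyl]furan-3-yl}pent-3-en-1-yl 3-methylbut-2-enoate
Product: 10 (S)-1-(5-ethynylfuran-3-yl)-4-methylpent-3-en-1-yl 3-methylbut-2-enoate
Conditions: Bu4NF, AcOH, THF, 0 °C
Reagents that add atoms: none
Why: Fluoride-induced protodesilylation of the alkynylsilane is fast, and buffering with acetic acid keeps the medium non-basic so the senecioate is neither cleaved nor deconjugated.

Step 6
Reactants: 11 (E)-(2-bromovinyl)trimethylsilane; 12 chromium hexacarbonyl Cr(CO)6
Product: 15 pentacarbonyl[(2E)-1-methoxy-3-(trimethylsilyl)prop-2-en-1-ylidene]chromium (zerovalent chromium), via vinyllithium 13 (not isolated), via lithium acylchromate 14 (not isolated)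
Conditions: t-BuLi (2 equiv), Et2O, −78 °C; Cr(CO)6, −78 °C to rt; Me3OBF4, CH2Cl2, 0 °C
Reagents that add atoms: trimethyloxonium tetrafluoroborate, C[O+](C)C.F[B-](F)(F)F (O-methyl group)
Why: Fischer carbene synthesis, in which bromine–lithium exchange keeps the E geometry, the vinyllithium adds to a carbonyl ligand of Cr(CO)6 to give the acylchromate, and the hard oxonium salt methylates its oxygen.

Step 7
Reactants: 10 (S)-1-(5-ethynylfuran-3-yl)-4-methylpent-3-en-1-yl 3-methylbut-2-enoate; 15 pentacarbonyl[(2E)-1-methoxy-3-(trimethylsilyl)prop-2-en-1-ylidene]chromium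
Product: 18 (S)-1-[5-(2-hydroxy-5-methoxyphenyl)furan-3-yl]-4-methylpent-3-en-1-yl 3-methylbut-2-enoate, via tricarbonylchromium arene complex 16 (not isolated), via aryl trimethylsilyl ether 17 (not isolated)
Conditions: 10 added slowly to 15 (1.5 equiv), THF (0.05 M), 50 °C, Ar; then air, Et2O, rt; then aq. citric acid, THF, rt
Reagents that add atoms: none
Why: This is a Dötz benzannulation of an alkenyl(alkoxy)carbene chromium complex with a terminal alkyne, in the known variant where a trans-β-silyl alkenyl complex stands in for the polymerisation-prone parent vinyl complex. Thermal loss of one CO lets the alkyne bind and insert into the Cr=C bond with its CH carbon joined to the carbene carbon; CO insertion then joins the furyl-bearing carbon to a carbonyl carbon and gives a chromium-bound dienylketene. A 6π-electrocyclisation between the ketene carbon and the silyl-bearing vinyl terminus closes the six-membered carbocycle as a cyclohexa-2,4-dienone. Aromatisation follows by 1,3-shift of SiMe3 from ring carbon C6 to the carbonyl oxygen, giving the aryl silyl ether as its Cr(CO)3 complex 16; air removes the metal and dilute acid cleaves the O–Si bond to phenol 18. No stereocentre is formed, and the (S)-centre is remote from the reacting atoms. The step needs regioselective insertion, set by furyl against hydrogen on the alkyne (a lapse is harmless, since both regioisomers oxidise to the same monosubstituted quinone), and chemoselectivity for the alkyne over the prenyl olefin, the senecioate and the furan diene, secured because only the unhindered terminal alkyne binds the unsaturated chromium centre readily and the alkynyl group makes the furan a poor diene.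

Step 8
Reactants: 18 (S)-1-[5-(2-hydroxy-5-methoxyphenyl)furan-3-yl]-4-methylpent-3-en-1-yl 3-methylbut-2-enoate
Product: 19 (S)-1-[5-(3,6-dioxocyclohexa-1,4-dien-1-yl)furan-3-yl]-4-methylpent-3-en-1-yl 3-methylbut-2-enoate
Conditions: PhI(OAc)2 (1.2 equiv), MeCN–H2O, 0 °C
Reagents that add atoms: water, O (oxygen of the quinone carbonyl at the former methoxy carbon)
Why: Hypervalent-iodine oxidation of a para-alkoxyphenol, in which the phenol oxygen binds iodine, two-electron oxidation lets water attack the methoxy-bearing para carbon and the hemiketal loses methanol to give the 1,4-quinone, a path that starts at the phenol and should spare the furan, the trisubstituted olefins, the ester and the stereocentre.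

**Compound list**

1 | 5-bromofuran-3-carbaldehyde | O=Cc1coc(Br)c1 | starting material
2 | (S)-1-(5-bromofuran-3-yl)but-3-en-1-yl diisopinocampheylborinate | C=CC[C@H](OB([C@@H]1C[C@@H]2C[C@@H](C2(C)C)[C@H]1C)[C@@H]1C[C@@H]2C[C@@H](C2(C)C)[C@H]1C)c1coc(Br)c1 | intermediate
3 | (S)-1-(5-bromofuran-3-yl)but-3-en-1-ol | C=CC[C@H](O)c1coc(Br)c1 | intermediate
4 | 2-methylbut-2-ene | CC=C(C)C | starting material
5 | (S)-1-(5-bromofuran-3-yl)-4-methylpent-3-en-1-ol | CC(C)=CC[C@H](O)c1coc(Br)c1 | intermediate
6 | 3-methylbut-2-enoic acid | CC(C)=CC(=O)O | starting material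
7 | (S)-1-(5-bromofuran-3-yl)-4-methylpent-3-en-1-yl 3-methylbut-2-enoate | CC(C)=CC[C@H](OC(=O)C=C(C)C)c1coc(Br)c1 | intermediate
8 | ethynyltrimethylsilane | C#C[Si](C)(C)C | starting material
9 | (S)-4-methyl-1-{5-[(trimethylsilyl)ethynyl]furan-3-yl}pent-3-en-1-yl 3-methylbut-2-enoate | CC(C)=CC[C@H](OC(=O)C=C(C)C)c1coc(C#C[Si](C)(C)C)c1 | intermediate
10 | (S)-1-(5-ethynylfuran-3-yl)-4-methylpent-3-en-1-yl 3-methylbut-2-enoate | CC(C)=CC[C@H](OC(=O)C=C(C)C)c1coc(C#C)c1 | intermediate
11 | (E)-(2-bromovinyl)trimethylsilane | Br/C=C/[Si](C)(C)C | starting material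
12 | chromium hexacarbonyl Cr(CO)6 | O=C=[Cr](=C=O)(=C=O)(=C=O)(=C=O)=C=O | starting material
13 | (E)-[2-(trimethylsilyl)vinyl]lithium | [Li]/C=C/[Si](C)(C)C | intermediate
14 | lithium pentacarbonyl[(2E)-1-oxido-3-(trimethylsilyl)prop-2-en-1-ylidene]chromate | [Li+].[O-]C(/C=C/[Si](C)(C)C)=[Cr](=C=O)(=C=O)(=C=O)(=C=O)=C=O | intermediate
15 | pentacarbonyl[(2E)-1-methoxy-3-(trimethylsilyl)prop-2-en-1-ylidene]chromium (zerovalent chromium) | COC(/C=C/[Si](C)(C)C)=[Cr](=C=O)(=C=O)(=C=O)(=C=O)=C=O | intermediate
16 | tricarbonylchromium complex of 17, metal η6-bound to the benzene ring (written as two components) | CC(C)=CC[C@H](OC(=O)C=C(C)C)c1coc(-c2cc(OC)ccc2O[Si](C)(C)C)c1.[Cr](=C=O)(=C=O)=C=O | intermediate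
17 | (S)-1-{5-[5-methoxy-2-(trimethylsilyloxy)phenyl]furan-3-yl}-4-methylpent-3-en-1-yl 3-methylbut-2-enoate | CC(C)=CC[C@H](OC(=O)C=C(C)C)c1coc(-c2cc(OC)ccc2O[Si](C)(C)C)c1 | intermediate
18 | (S)-1-[5-(2-hydroxy-5-methoxyphenyl)furan-3-yl]-4-methylpent-3-en-1-yl 3-methylbut-2-enoate | CC(C)=CC[C@H](OC(=O)C=C(C)C)c1coc(-c2cc(OC)ccc2O)c1 | intermediate
19 | (S)-1-[5-(3,6-dioxocyclohexa-1,4-dien-1-yl)furan-3-yl]-4-methylpent-3-en-1-yl 3-methylbut-2-enoate (CNP0314322.1) | CC(C)=CC[C@H](OC(=O)C=C(C)C)c1coc(C2=CC(=O)C=CC2=O)c1 | target

**Step count**

Total steps: 8. Longest linear sequence: 7 steps (steps 1, 2, 3, 4, 5, 7, 8 from aldehyde 1); the carbene branch (step 6) joins at step 7.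

**Steps most likely to fail, with fallbacks**

Step 7. The alkenyl carbene complex may be used up by self-condensation or by cycloaddition to the furan before the alkyne inserts. The terminal alkyne may also insert more than once. A third failure is that the hydrogen on C6 of the dienone shifts in place of silicon, which would leave the silyl group on the ring. The fallback drops the ring construction for a cross-coupling. It sets out from bromide 7: Suzuki–Miyaura coupling with commercial (2-hydroxy-5-methoxyphenyl)boronic acid (Pd(OAc)2, SPhos, K3PO4, THF–H2O, 40 °C) joins furan C2 to the preformed arene and should give phenol 18 directly. The route resumes at 18 with step 8. This detour makes no compound outside the list (F0).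

Step 6. O-Methylation of the lithium acylchromate may lose out to hydrolysis of the oxonium salt or to conjugate addition and oligomerisation of the alkenyl acylate during the solvent change. The fallback sets out from lithium acylchromate 14 and forms the C–OMe bond by acylation and alcoholysis in place of alkylation. Cation exchange with Me4NBr in water should precipitate the storable tetramethylammonium acylchromate F1. Acetyl bromide in CH2Cl2 at −40 °C converts it to the acetoxycarbene complex F2, and added methanol displaces acetate at the carbene carbon by addition–elimination. This returns to the route at 15.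

Step 8. Over-oxidation is the risk: the oxidant, or the quinone as it forms, may attack the electron-rich furan (oxidative ring opening or coupling) in the aqueous oxidising medium. The fallback sets out from phenol 18 and separates oxidation from release of the quinone. PhI(OAc)2 in dry MeOH at 0 °C should trap the oxidised ring as the quinone monoketal F3, which is isolated free of oxidant. Hydrolysis with dilute aqueous oxalic acid in THF then gives 19.

**Further compounds**

F0 | step 7 | none | none
F1 | step 6 | tetramethylammonium pentacarbonyl[(2E)-1-oxido-3-(trimethylsilyl)prop-2-en-1-ylidene]chromate | C[N+](C)(C)C.[O-]C(/C=C/[Si](C)(C)C)=[Cr](=C=O)(=C=O)(=C=O)(=C=O)=C=O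
F2 | step 6 | pentacarbonyl[(2E)-1-acetoxy-3-(trimethylsilyl)prop-2-en-1-ylidene]chromium | CC(=O)OC(/C=C/[Si](C)(C)C)=[Cr](=C=O)(=C=O)(=C=O)(=C=O)=C=O
F3 | step 8 | (S)-1-[5-(3,3-dimethoxy-6-oxocyclohexa-1,4-dien-1-yl)furan-3-yl]-4-methylpent-3-en-1-yl 3-methylbut-2-enoate | CC(C)=CC[C@H](OC(=O)C=C(C)C)c1coc(C2=CC(OC)(OC)C=CC2=O)c1
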